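**Plan**

- The only ring to be made is the dione ring. Locants: C1 = ketone peri to the C8 hydroxyl, C2 = C(Cl)CH3, C3 = carbinol, C4 = second ketone, C4a/C8a = ring fusion. It is cut at C1–C2: C2 holds Cl and CH3 next to the C1 aryl ketone, so this bond plus one methyl hydrogen equals an aldehyde on C8a added Markovnikov across a 1-chlorovinyl group on C3.
- Further cuts: C4–C4a (aryllithium + Weinreb amide), the chloroalkene back to an alkyne, C3–C2 (alkynylation of an α-keto ester), C3–CH2 (dithiane alkylation) and the geranyl–carbon bond of the side chain (dienolate alkylation).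
- Forward: the C15 side-chain bromide is made first, then the α-keto ester, the alkynyl carbinol, the chlorovinyl carbinol Weinreb amide and the aryl ketone (arene from 5-bromoresorcinol). The ring closes in the last C–C bond formation and desilylation ends the route.
- Stereochemistry: C3 comes from a catalytic asymmetric alkynylation (reagent control). C2 is set in the ring closure, directed by C3 and reinforced by a matched chiral carbene. The E alkene is carried in from geranyl bromide.

Key step: step 17

Assumption: the facial sense of the alkynylation in step 7 is taken to follow the ligand antipode, so the ligand enantiomer that delivers the (R)-carbinol 13 is used (the same centre is S from 15 onward only because the CIP priorities change).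

**Step 1**
Reactants: 1 methyl 3-methylbut-2-enoate; 2 geranyl bromide
Product: 4 methyl (4E)-5,9-dimethyl-2-(prop-1-en-2-yl)deca-4,8-dienoate as the racemate, via lithium dienolate 3 (not isolated)
Conditions: LDA, THF–DMPU, −78 °C; then 2, −78 → 0 °C
Reagents that add atoms: none
Why: Deconjugative α-alkylation of an extended ester enolate, in which the γ-deprotonated dienolate should react at its α-carbon by SN2 displacement of the primary allylic bromide without touching the E alkene of the geranyl unit.

**Step 2**
Reactants: 4 methyl (4E)-5,9-dimethyl-2-(prop-1-en-2-yl)deca-4,8-dienoate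
Product: 5 methyl (4E)-5,9-dimethyl-2-(propan-2-ylidene)deca-4,8-dienoate
Conditions: KOt-Bu (0.3 equiv), t-BuOH–THF, 0 °C → rt
Reagents that add atoms: none
Why: Base-mediated alkene isomerisation under equilibrating conditions (reversible dienolate formation in a protic medium) should move the 1,1-disubstituted alkene into conjugation as the tetrasubstituted enoate and at the same time removes the α-stereocentre.

**Step 3**
Reactants: 5 methyl (4E)-5,9-dimethyl-2-(propan-2-ylidene)deca-4,8-dienoate
Product: 6 (4E)-5,9-dimethyl-2-(propan-2-ylidene)deca-4,8-dien-1-ol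
Conditions: DIBAL-H (2.5 equiv), CH2Cl2, −78 → 0 °C; Rochelle salt work-up
Reagents that add atoms: none
Why: 1,2-Reduction of the enoate by DIBAL-H should give the allylic alcohol and leave the isolated alkenes alone.

**Step 4**
Reactants: 6 (4E)-5,9-dimethyl-2-(propan-2-ylidene)deca-4,8-dien-1-ol
Product: 7 (5E)-3-(bromomethyl)-2,6,10-trimethylundeca-2,5,9-triene
Conditions: CBr4, PPh3, CH2Cl2, 0 °C; used directly
Reagents that add atoms: carbon tetrabromide, BrC(Br)(Br)Br
Why: Appel bromination converts the primary allylic alcohol by SN2 attack of bromide on the alkoxyphosphonium ion under neutral conditions, which avoids acid-induced cyclisation or allylic transposition of the polyene.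

**Step 5**
Reactants: 7 (5E)-3-(bromomethyl)-2,6,10-trimethylundeca-2,5,9-triene; 8 ethyl 1,3-dithiane-2-carboxylate
Product: 10 ethyl 2-[(4E)-5,9-dimethyl-2-(propan-2-ylidene)deca-4,8-dien-1-yl]-1,3-dithiane-2-carboxylate, via sodium dithianyl enolate 9 (not isolated)
Conditions: NaH, DMF–toluene (1:1), 0 °C; then 7, 0 °C → rt
Reagents that add atoms: none
Why: Alkylation of the doubly stabilised dithiane ester anion (a masked acyl anion, Corey–Seebach-type umpolung) should proceed by SN2 at the unhindered primary allylic carbon and not at the tetrasubstituted alkene terminus.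

**Step 6**
Reactants: 10 ethyl 2-[(4E)-5,9-dimethyl-2-(propan-2-ylidene)deca-4,8-dien-1-yl]-1,3-dithiane-2-carboxylate
Product: 11 ethyl (6E)-7,11-dimethyl-2-oxo-4-(propan-2-ylidene)dodeca-6,10-dienoate
Conditions: PhI(OCOCF3)2 (1.5 equiv), NaHCO3, MeCN–H2O (9:1), 0 °C, short reaction time
Reagents that add atoms: water, O
Why: Oxidative dethioacetalisation with a hypervalent iodine reagent, in which sulfur is oxidised much faster than the alkenes and water then releases the ketone, while the bicarbonate buffer protects the acid-sensitive polyene and the enolisable α-keto ester.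

**Step 7**
Reactants: 11 ethyl (6E)-7,11-dimethyl-2-oxo-4-(propan-2-ylidene)dodeca-6,10-dienoate; 12 ethynyltri(propan-2-yl)silane
Product: 13 ethyl (2R,6E)-2-hydroxy-7,11-dimethyl-4-(propan-2-ylidene)-2-{[tri(propan-2-yl)silyl]ethynyl}dodeca-6,10-dienoate
Conditions: 12 (1.5 equiv), CuOt-Bu (10 mol %), chiral prolinol-derived hydroxy aminophosphine ligand (12 mol %, enantiomer giving the R carbinol), t-BuOH, 25 °C
Reagents that add atoms: none
Why: Catalytic asymmetric direct alkynylation of an α-keto ester, in which the chiral copper(I) acetylide attacks one face of the ester-activated ketone held by the ligand hydroxyl group and so sets the C3 carbinol centre under reagent control.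

**Step 8**
Reactants: 13 ethyl (2R,6E)-2-hydroxy-7,11-dimethyl-4-(propan-2-ylidene)-2-{[tri(propan-2-yl)silyl]ethynyl}dodeca-6,10-dienoate
Product: 14 ethyl (2R,6E)-2-ethynyl-2-hydroxy-7,11-dimethyl-4-(propan-2-ylidene)dodeca-6,10-dienoate
Conditions: TBAF (1.2 equiv), AcOH (1.2 equiv), THF, 0 °C → rt
Reagents that add atoms: none
Why: Fluoride-induced protodesilylation of the alkynylsilane, buffered with acetic acid so that the α-hydroxy ester is not exposed to hydroxide.

**Step 9**
Reactants: 14 ethyl (2R,6E)-2-ethynyl-2-hydroxy-7,11-dimethyl-4-(propan-2-ylidene)dodeca-6,10-dienoate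
Product: 16 ethyl (2S,6E)-2-(1-chloroethenyl)-2-hydroxy-7,11-dimethyl-4-(propan-2-ylidene)dodeca-6,10-dienoate, via alkenylstannane 15 (not isolated)
Conditions: Bu3SnH (1.1 equiv), [Cp*RuCl]4 (2.5 mol %), CH2Cl2, rt; solvent exchange; CuCl2 (2.5 equiv), THF, rt
Reagents that add atoms: copper(II) chloride, Cl[Cu]Cl; tributyltin hydride, CCCC[SnH](CCCC)CCCC (supplies the new C–H hydrogen and the tin of 15)
Why: Hydroxyl-directed ruthenium-catalysed hydrostannation should place tin on the alkyne carbon next to the carbinol (Markovnikov), and copper(II)-mediated ipso chlorodestannylation then gives the 1-chlorovinyl group without the acid that would hydrochlorinate or cyclise the tri- and tetrasubstituted alkenes.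

**Step 10**
Reactants: 16 ethyl (2S,6E)-2-(1-chloroethenyl)-2-hydroxy-7,11-dimethyl-4-(propan-2-ylidene)dodeca-6,10-dienoate
Product: 17 (2S,6E)-2-(1-chloroethenyl)-2-hydroxy-N-methoxy-N,7,11-trimethyl-4-(propan-2-ylidene)dodeca-6,10-dienamide
Conditions: MeNH(OMe)·HCl (5 equiv), i-PrMgCl (10 equiv), THF, −20 → 0 °C
Reagents that add atoms: N,O-dimethylhydroxylamine hydrochloride, CNOC.Cl
Why: Weinreb amide formation by aminolysis of the ester with the chloromagnesium amide, which the neighbouring magnesium alkoxide should assist by chelation, while the vinyl chloride is inert to the Grignard base at this temperature.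

**Step 11**
Reactants: 17 (2S,6E)-2-(1-chloroethenyl)-2-hydroxy-N-methoxy-N,7,11-trimethyl-4-(propan-2-ylidene)dodeca-6,10-dienamide
Product: 18 (2S,6E)-2-(1-chloroethenyl)-N-methoxy-N,7,11-trimethyl-4-(propan-2-ylidene)-2-(triethylsilyloxy)dodeca-6,10-dienamide
Conditions: TESOTf (1.5 equiv), 2,6-lutidine (3 equiv), CH2Cl2, −78 → 0 °C
Reagents that add atoms: triethylsilyl trifluoromethanesulfonate, CC[Si](CC)(CC)OS(=O)(=O)C(F)(F)F
Why: Silylation of the hindered tertiary alcohol with a silyl triflate and a non-nucleophilic base gives a silyl ether that later blocks lactol and epoxide formation and can be removed with fluoride.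

**Step 12**
Reactants: 19 5-bromoresorcinol
Product: 21 2-bromo-4,6-dihydroxybenzaldehyde, via aryl iminium chloride 20 (not isolated)
Conditions: POCl3, DMF, MeCN, 0 °C → rt; then H2O, 50 °C
Reagents that add atoms: N,N-dimethylformamide, CN(C)C=O; water, O
Why: Vilsmeier–Haack formylation, in which the chloroiminium ion should attack the position ortho to one hydroxyl and para to the other (the two such positions are equivalent) in preference to the more crowded carbon between the hydroxyls, and hydrolysis of the iminium salt releases the aldehyde.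

**Step 13**
Reactants: 21 2-bromo-4,6-dihydroxybenzaldehyde
Product: 22 2-bromo-4,6-bis(tert-butyldimethylsilyloxy)benzaldehyde
Conditions: TBSCl (2.5 equiv), imidazole (5 equiv), DMF, rt
Reagents that add atoms: tert-butyldimethylsilyl chloride, CC(C)(C)[Si](C)(C)Cl
Why: Imidazole-promoted silylation of both phenols gives aryl silyl ethers that tolerate the organolithium and carbene steps and are cleaved by fluoride at the end.

**Step 14**
Reactants: 22 2-bromo-4,6-bis(tert-butyldimethylsilyloxy)benzaldehyde
Product: 23 1-bromo-3,5-bis(tert-butyldimethylsilyloxy)-2-(dimethoxymethyl)benzene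
Conditions: HC(OMe)3 (5 equiv), PPTS (5 mol %), MeOH, rt; Et3N quench
Reagents that add atoms: trimethyl orthoformate, COC(OC)OC
Why: Acid-catalysed acetalisation driven by the orthoformate masks the aldehyde for the organolithium step, and the weak acid should leave the aryl silyl ethers intact.

**Step 15**
Reactants: 23 1-bromo-3,5-bis(tert-butyldimethylsilyloxy)-2-(dimethoxymethyl)benzene; 18 (2S,6E)-2-(1-chloroethenyl)-N-methoxy-N,7,11-trimethyl-4-(propan-2-ylidene)-2-(triethylsilyloxy)dodeca-6,10-dienamide
Product: 25 (2S,6E)-1-[3,5-bis(tert-butyldimethylsilyloxy)-2-(dimethoxymethyl)phenyl]-2-(1-chloroethenyl)-7,11-dimethyl-4-(propan-2-ylidene)-2-(triethylsilyloxy)dodeca-6,10-dien-1-one, via aryllithium 24 (not isolated)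
Conditions: 23 (1.25 equiv), n-BuLi (1.2 equiv), THF, −78 °C; then 18, −78 → −40 °C; aq. NH4Cl
Reagents that add atoms: none
Why: Bromine–lithium exchange followed by acylation of the aryllithium with the Weinreb amide, whose chelated tetrahedral intermediate prevents over-addition, should give the C4–C4a bond while the vinyl chloride and the silyl ethers stay inert at low temperature.

**Step 16**
Reactants: 25 (2S,6E)-1-[3,5-bis(tert-butyldimethylsilyloxy)-2-(dimethoxymethyl)phenyl]-2-(1-chloroethenyl)-7,11-dimethyl-4-(propan-2-ylidene)-2-(triethylsilyloxy)dodeca-6,10-dien-1-one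
Product: 26 4,6-bis(tert-butyldimethylsilyloxy)-2-[(2S,6E)-2-(1-chloroethenyl)-7,11-dimethyl-4-(propan-2-ylidene)-2-(triethylsilyloxy)dodeca-6,10-dienoyl]benzaldehyde
Conditions: PPTS (10 mol %), acetone–H2O (10:1), rt
Reagents that add atoms: water, O
Why: Acid-catalysed acetal hydrolysis should be fast here because the siloxy groups ortho and para to the acetal carbon stabilise the oxocarbenium ion, so that conditions mild enough for the tertiary silyl ether, the aryl silyl ethers and the polyene suffice.

**Step 17**
Reactants: 26 4,6-bis(tert-butyldimethylsilyloxy)-2-[(2S,6E)-2-(1-chloroethenyl)-7,11-dimethyl-4-(propan-2-ylidene)-2-(triethylsilyloxy)dodeca-6,10-dienoyl]benzaldehyde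
Product: 27 (2R,3S)-6,8-bis(tert-butyldimethylsilyloxy)-2-chloro-3-[(4E)-5,9-dimethyl-2-(propan-2-ylidene)deca-4,8-dien-1-yl]-2-methyl-3-(triethylsilyloxy)-2,3-dihydronaphthalene-1,4-dione
Conditions: chiral aminoindanol-derived N-mesityl triazolium tetrafluoroborate (20 mol %, matched enantiomer), DBU (20 mol %), 1,4-dioxane, 80 °C
Reagents that add atoms: none
Why: Proposed new method: the triazolylidene adds to the C8a aldehyde and proton transfer gives the Breslow enaminol, whose O–H and nucleophilic carbon then add across the 1-chlorovinyl group through a five-centre, concerted but asynchronous ene-type (Conia-ene-like) transition state, the proton going to the terminal CH2 and the acyl carbon to the chlorine-bearing carbon, after which loss of the carbene leaves the C1 ketone; the closest known reaction type is the carbene-catalysed intramolecular hydroacylation of unactivated 1,1-disubstituted alkenes to α-quaternary ketones. The dione ring closes in a 6-exo-trig mode, forming C1–C2 and turning the exocyclic CH2 into the C2 methyl group. Markovnikov regiochemistry is needed and should be secured because the partial positive charge of the asynchronous transition state develops on the internal carbon, where the chlorine lone pairs stabilise it, and because only the exo array lets the enol proton reach the terminal carbon. The new C2 centre is controlled by C3: the nascent methyl has to lie beside the enol O–H and is therefore pseudo-equatorial, which puts chlorine pseudo-axial, and the C3 siloxy group should take the opposite pseudo-axial site with the bulky side-chain CH2 pseudo-equatorial, giving the trans Cl/O (2R,3S) isomer, a bias the chosen triazolium enantiomer is meant to reinforce. Chemoselectivity rests on the ortho arrangement, which brings only the chlorovinyl group within reach of the acyl carbon (the side-chain alkenes cannot attain a six-membered array), and on the C3 silyl ether, which excludes lactol formation with the aldehyde and later alkoxide attack on the C–Cl carbon.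

**Step 18**
Reactants: 27 (2R,3S)-6,8-bis(tert-butyldimethylsilyloxy)-2-chloro-3-[(4E)-5,9-dimethyl-2-(propan-2-ylidene)deca-4,8-dien-1-yl]-2-methyl-3-(triethylsilyloxy)-2,3-dihydronaphthalene-1,4-dione
Product: 28 (2R,3S)-2-chloro-3-[(4E)-5,9-dimethyl-2-(propan-2-ylidene)deca-4,8-dien-1-yl]-3,6,8-trihydroxy-2-methyl-2,3-dihydronaphthalene-1,4-dione
Conditions: HF·pyridine, pyridine, THF, 0 °C → rt
Reagents that add atoms: none
Why: Fluoride-mediated cleavage of the triethylsilyl and both aryl silyl ethers under buffered, non-basic conditions, so that the trans-chlorohydrin should not close to the epoxide and the tertiary α-ketol should not rearrange.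

**Compound list**

1 | methyl 3-methylbut-2-enoate | COC(=O)C=C(C)C | starting material
2 | geranyl bromide, (2E)-1-bromo-3,7-dimethylocta-2,6-diene | CC(C)=CCC/C(C)=C/CBr | starting material
3 | lithium dienolate of 1 (lithium 1-methoxy-3-methylbuta-1,3-dien-1-olate) | COC(O[Li])=CC(C)=C | intermediate
4 | methyl (4E)-5,9-dimethyl-2-(prop-1-en-2-yl)deca-4,8-dienoate, racemic at C2 | CC(C)=CCC/C(C)=C/CC(C(C)=C)C(=O)OC | intermediate
5 | methyl (4E)-5,9-dimethyl-2-(propan-2-ylidene)deca-4,8-dienoate | CC(C)=CCC/C(C)=C/CC(C(=O)OC)=C(C)C | intermediate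
6 | (4E)-5,9-dimethyl-2-(propan-2-ylidene)deca-4,8-dien-1-ol | CC(C)=CCC/C(C)=C/CC(CO)=C(C)C | intermediate
7 | (5E)-3-(bromomethyl)-2,6,10-trimethylundeca-2,5,9-triene | CC(C)=CCC/C(C)=C/CC(CBr)=C(C)C | intermediate
8 | ethyl 1,3-dithiane-2-carboxylate | CCOC(=O)C1SCCCS1 | starting material
9 | sodium enolate of 8 | CCOC(O[Na])=C1SCCCS1 | intermediate
10 | ethyl 2-[(4E)-5,9-dimethyl-2-(propan-2-ylidene)deca-4,8-dien-1-yl]-1,3-dithiane-2-carboxylate | CC(C)=CCC/C(C)=C/CC(CC1(C(=O)OCC)SCCCS1)=C(C)C | intermediate
11 | ethyl (6E)-7,11-dimethyl-2-oxo-4-(propan-2-ylidene)dodeca-6,10-dienoate | CC(C)=CCC/C(C)=C/CC(CC(=O)C(=O)OCC)=C(C)C | intermediate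
12 | ethynyltri(propan-2-yl)silane (TIPS-acetylene) | C#C[Si](C(C)C)(C(C)C)C(C)C | starting material
13 | ethyl (2R,6E)-2-hydroxy-7,11-dimethyl-4-(propan-2-ylidene)-2-{[tri(propan-2-yl)silyl]ethynyl}dodeca-6,10-dienoate | CC(C)=CCC/C(C)=C/CC(C[C@@](O)(C#C[Si](C(C)C)(C(C)C)C(C)C)C(=O)OCC)=C(C)C | intermediate
14 | ethyl (2R,6E)-2-ethynyl-2-hydroxy-7,11-dimethyl-4-(propan-2-ylidene)dodeca-6,10-dienoate | CC(C)=CCC/C(C)=C/CC(C[C@@](O)(C#C)C(=O)OCC)=C(C)C | intermediate
15 | ethyl (2S,6E)-2-hydroxy-7,11-dimethyl-4-(propan-2-ylidene)-2-[1-(tributylstannyl)ethenyl]dodeca-6,10-dienoate | CC(C)=CCC/C(C)=C/CC(C[C@@](O)(C(=C)[Sn](CCCC)(CCCC)CCCC)C(=O)OCC)=C(C)C | intermediate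
16 | ethyl (2S,6E)-2-(1-chloroethenyl)-2-hydroxy-7,11-dimethyl-4-(propan-2-ylidene)dodeca-6,10-dienoate | CC(C)=CCC/C(C)=C/CC(C[C@@](O)(C(Cl)=C)C(=O)OCC)=C(C)C | intermediate
17 | (2S,6E)-2-(1-chloroethenyl)-2-hydroxy-N-methoxy-N,7,11-trimethyl-4-(propan-2-ylidene)dodeca-6,10-dienamide | CC(C)=CCC/C(C)=C/CC(C[C@@](O)(C(Cl)=C)C(=O)N(C)OC)=C(C)C | intermediate
18 | (2S,6E)-2-(1-chloroethenyl)-N-methoxy-N,7,11-trimethyl-4-(propan-2-ylidene)-2-(triethylsilyloxy)dodeca-6,10-dienamide | CC(C)=CCC/C(C)=C/CC(C[C@@](O[Si](CC)(CC)CC)(C(Cl)=C)C(=O)N(C)OC)=C(C)C | intermediate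
19 | 5-bromoresorcinol (5-bromobenzene-1,3-diol) | Oc1cc(O)cc(Br)c1 | starting material
20 | N-[(2-bromo-4,6-dihydroxyphenyl)methylidene]-N-methylmethanaminium chloride | C[N+](C)=Cc1c(O)cc(O)cc1Br.[Cl-] | intermediate
21 | 2-bromo-4,6-dihydroxybenzaldehyde | O=Cc1c(O)cc(O)cc1Br | intermediate
22 | 2-bromo-4,6-bis(tert-butyldimethylsilyloxy)benzaldehyde | O=Cc1c(O[Si](C)(C)C(C)(C)C)cc(O[Si](C)(C)C(C)(C)C)cc1Br | intermediate
23 | 1-bromo-3,5-bis(tert-butyldimethylsilyloxy)-2-(dimethoxymethyl)benzene | COC(OC)c1c(O[Si](C)(C)C(C)(C)C)cc(O[Si](C)(C)C(C)(C)C)cc1Br | intermediate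
24 | [3,5-bis(tert-butyldimethylsilyloxy)-2-(dimethoxymethyl)phenyl]lithium | COC(OC)c1c(O[Si](C)(C)C(C)(C)C)cc(O[Si](C)(C)C(C)(C)C)cc1[Li] | intermediate
25 | (2S,6E)-1-[3,5-bis(tert-butyldimethylsilyloxy)-2-(dimethoxymethyl)phenyl]-2-(1-chloroethenyl)-7,11-dimethyl-4-(propan-2-ylidene)-2-(triethylsilyloxy)dodeca-6,10-dien-1-one | CC(C)=CCC/C(C)=C/CC(C[C@@](O[Si](CC)(CC)CC)(C(Cl)=C)C(=O)c1cc(O[Si](C)(C)C(C)(C)C)cc(O[Si](C)(C)C(C)(C)C)c1C(OC)OC)=C(C)C | intermediate
26 | 4,6-bis(tert-butyldimethylsilyloxy)-2-[(2S,6E)-2-(1-chloroethenyl)-7,11-dimethyl-4-(propan-2-ylidene)-2-(triethylsilyloxy)dodeca-6,10-dienoyl]benzaldehyde | CC(C)=CCC/C(C)=C/CC(C[C@@](O[Si](CC)(CC)CC)(C(Cl)=C)C(=O)c1cc(O[Si](C)(C)C(C)(C)C)cc(O[Si](C)(C)C(C)(C)C)c1C=O)=C(C)C | intermediate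
27 | (2R,3S)-6,8-bis(tert-butyldimethylsilyloxy)-2-chloro-3-[(4E)-5,9-dimethyl-2-(propan-2-ylidene)deca-4,8-dien-1-yl]-2-methyl-3-(triethylsilyloxy)-2,3-dihydronaphthalene-1,4-dione | CC(C)=CCC/C(C)=C/CC(C[C@]1(O[Si](CC)(CC)CC)C(=O)c2cc(O[Si](C)(C)C(C)(C)C)cc(O[Si](C)(C)C(C)(C)C)c2C(=O)[C@]1(C)Cl)=C(C)C | intermediate
28 | (2R,3S)-2-chloro-3-[(4E)-5,9-dimethyl-2-(propan-2-ylidene)deca-4,8-dien-1-yl]-3,6,8-trihydroxy-2-methyl-2,3-dihydronaphthalene-1,4-dione | CC(C)=CCC/C(C)=C/CC(C[C@]1(O)C(=O)c2cc(O)cc(O)c2C(=O)[C@]1(C)Cl)=C(C)C | target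

**Step count**

Total: 18 steps. Longest linear sequence: 15 steps (steps 1–11 and 15–18); the arene branch (steps 12–14) joins at step 15.

**Steps most likely to fail**

1. Step 17 (ring closure). The carbene may fail to add to the aldehyde, which is flanked on both sides. Hydride transfer from the carbene–aldehyde adduct to the neighbouring ketone (redox lactonisation) may outrun proton transfer to the chloroalkene. Facial selectivity at C2 may be poor. The fallback sets out from 26 and forms the same C1–C2 bond by a radical route of known type, a metal-hydride hydrogen-atom-transfer reductive cyclisation of an alkene onto a carbonyl group (Fe(acac)3, PhSiH3, EtOH–ethylene glycol, 60 °C). Hydrogen-atom transfer to the terminal CH2 of the chloroalkene gives the tertiary α-chloro radical at C2, which adds 6-exo to the aldehyde carbon; radicals formed at the side-chain alkenes have no acceptor within reach. This should give 5,7-bis(tert-butyldimethylsilyloxy)-3-chloro-2-[(4E)-5,9-dimethyl-2-(propan-2-ylidene)deca-4,8-dien-1-yl]-4-hydroxy-3-methyl-2-(triethylsilyloxy)-3,4-dihydronaphthalen-1(2H)-one F1 as a mixture of carbinol epimers. Oxidation of the secondary alcohol with Dess–Martin periodinane (NaHCO3, CH2Cl2) comes back to the route at 27.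

2. Step 7 (asymmetric alkynylation). Enantioselectivity may erode, or the basic copper alkoxide may enolise the α-keto ester and move the β,γ-alkene into conjugation before the acetylide adds. The fallback sets out from 11: ethynylmagnesium bromide (THF, −78 °C) adds to the keto group, which is far more electrophilic than the ester, to give racemic ethyl (6E)-2-ethynyl-2-hydroxy-7,11-dimethyl-4-(propan-2-ylidene)dodeca-6,10-dienoate F2 directly at the desilylated stage. Resolution by preparative chromatography on a chiral stationary phase then delivers the (R)-enantiomer, which is 14, so the route is rejoined at 14 without passing through 13.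

3. Step 15 (aryl ketone formation). Addition of the ortho-substituted aryllithium to the neopentyl-type amide may be slow, so that base-induced loss of the N-methoxy group from the amide or decay of the aryllithium on warming takes over. The fallback sets out from 18: DIBAL-H (THF, −78 °C) reduces the Weinreb amide to (2S,6E)-2-(1-chloroethenyl)-7,11-dimethyl-4-(propan-2-ylidene)-2-(triethylsilyloxy)dodeca-6,10-dienal F3. Aryllithium 24, generated from 23 as in step 15, adds to this much more reactive carbonyl group to give (2S,6E)-1-[3,5-bis(tert-butyldimethylsilyloxy)-2-(dimethoxymethyl)phenyl]-2-(1-chloroethenyl)-7,11-dimethyl-4-(propan-2-ylidene)-2-(triethylsilyloxy)dodeca-6,10-dien-1-ol F4 as a mixture of carbinol epimers. Dess–Martin periodinane (NaHCO3, CH2Cl2) oxidises it to the ketone, coming back to the route at 25.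

**Further compounds**

F1 | step 17 | 5,7-bis(tert-butyldimethylsilyloxy)-3-chloro-2-[(4E)-5,9-dimethyl-2-(propan-2-ylidene)deca-4,8-dien-1-yl]-4-hydroxy-3-methyl-2-(triethylsilyloxy)-3,4-dihydronaphthalen-1(2H)-one (quaternary centres as in 27, both carbinol epimers) | CC(C)=CCC/C(C)=C/CC(C[C@]1(O[Si](CC)(CC)CC)C(=O)c2cc(O[Si](C)(C)C(C)(C)C)cc(O[Si](C)(C)C(C)(C)C)c2C(O)[C@]1(C)Cl)=C(C)C
F2 | step 7 | racemic ethyl (6E)-2-ethynyl-2-hydroxy-7,11-dimethyl-4-(propan-2-ylidene)dodeca-6,10-dienoate | CC(C)=CCC/C(C)=C/CC(CC(O)(C#C)C(=O)OCC)=C(C)C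
F3 | step 15 | (2S,6E)-2-(1-chloroethenyl)-7,11-dimethyl-4-(propan-2-ylidene)-2-(triethylsilyloxy)dodeca-6,10-dienal | CC(C)=CCC/C(C)=C/CC(C[C@@](O[Si](CC)(CC)CC)(C(Cl)=C)C=O)=C(C)C
F4 | step 15 | (2S,6E)-1-[3,5-bis(tert-butyldimethylsilyloxy)-2-(dimethoxymethyl)phenyl]-2-(1-chloroethenyl)-7,11-dimethyl-4-(propan-2-ylidene)-2-(triethylsilyloxy)dodeca-6,10-dien-1-ol (both carbinol epimers) | CC(C)=CCC/C(C)=C/CC(C[C@@](O[Si](CC)(CC)CC)(C(Cl)=C)C(O)c1cc(O[Si](C)(C)C(C)(C)C)cc(O[Si](C)(C)C(C)(C)C)c1C(OC)OC)=C(C)C
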